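**Retrosynthetic overview**
1. Ustusoic acid B ⇐ aqueous acid (tert-butyl ester, C12 acetal) ⇐ 6-O-acylation of a 6β,9α-diol ⇐ hydride reduction of a 9α-hydroxy-7-en-6-one ⇐ singlet oxygen across C6/C9 of a ring-B 6,8-diene ester.
2. That diene ⇐ one aminocatalytic inverse-demand [4+2]/amine loss of an acyclic aldehyde–dienoate: C5–C10 first (ring A), then C6–C7 (ring B), so both rings and both ring-fusion centres arise in one operation.
3. Enabling feature: on ring B the C6 oxygen and the C9 carboxyl (C11) stand 1,4 across C7=C8. C5 is therefore the α-carbon of a C6 aldehyde (enamine donor) and C10 the β-carbon of a C9 acrylate (acceptor), and the C6=C7–C8=C9 diene left after amine loss takes up O2 exactly at C6 and C9.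
4. Aldehyde–dienoate ⇐ Stille coupling (C8–C9) of a 2-stannylacrolein acetal (C7, C8, C12) with an α-iodo enoate from syn-carbocupration/iodination of a ynoate (C9, C10, C11) ⇐ 3,3-dimethylpentane-1,5-diol (C2–C6) plus a propargyl unit.
5. Ring order: A, then B, both in the key step; no ring exists before it.

Key step: step 10

Remark: positions are numbered as in drimanes (C1–C10 ring carbons, C11 the carboxyl on C9, C12 the formyl carbon on C8); the target is taken as the open 11-acid/12-aldehyde as drawn, any lactol ring tautomer being in equilibrium with it.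

Step 1
Reactants: 1 3,3-dimethylpentane-1,5-diol
Product: 2 5-[(tert-butyldimethylsilyl)oxy]-3,3-dimethylpentan-1-ol
Conditions: NaH (1.0 equiv), THF, 0 → 23 °C; then TBSCl, 23 °C
Reagents that add atoms: tert-butyldimethylsilyl chloride, CC(C)(C)[Si](C)(C)Cl
Why: O-silylation of the sparingly soluble monosodium alkoxide of a symmetric diol should stop at the mono-silyl ether, which tells the C6 end from the C2 end.

Step 2
Reactants: 2 5-[(tert-butyldimethylsilyl)oxy]-3,3-dimethylpentan-1-ol
Product: 3 tert-butyl[(5-iodo-3,3-dimethylpentyl)oxy]dimethylsilane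
Conditions: I2, PPh3, imidazole, CH2Cl2, 0 → 23 °C
Reagents that add atoms: iodine, [I][I]
Why: Appel iodination of an unhindered primary alcohol; the silyl ether is stable to the buffered conditions.

Step 3
Reactants: 3 tert-butyl[(5-iodo-3,3-dimethylpentyl)oxy]dimethylsilane
Product: 4 tert-butyl{[3,3-dimethyl-8-(trimethylsilyl)oct-7-yn-1-yl]oxy}dimethylsilane
Conditions: 1-(trimethylsilyl)propyne, n-BuLi, THF, −78 → −20 °C; then 3, DMPU, −78 → 23 °C
Reagents that add atoms: 1-(trimethylsilyl)propyne, CC#C[Si](C)(C)C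
Why: SN2 alkylation of the propargylic lithium reagent by a primary iodide; the silyl group steers the reaction to the propargyl (not allenyl) product and installs C1, C10 and C9.

Step 4
Reactants: 4 tert-butyl{[3,3-dimethyl-8-(trimethylsilyl)oct-7-yn-1-yl]oxy}dimethylsilane
Product: 6 tert-butyl 9-[(tert-butyldimethylsilyl)oxy]-7,7-dimethylnon-2-ynoate, via lithium acetylide 5 (not isolated)
Conditions: MeLi·LiBr, THF, 0 → 23 °C; then Boc2O, −78 → 0 °C
Reagents that add atoms: di-tert-butyl dicarbonate, CC(C)(C)OC(=O)OC(=O)OC(C)(C)C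
Why: C-desilylation of the alkynylsilane by methyllithium gives the lithium acetylide directly, and its alkoxycarbonylation with the dicarbonate gives the tert-butyl ynoate (C11).

Step 5
Reactants: 6 tert-butyl 9-[(tert-butyldimethylsilyl)oxy]-7,7-dimethylnon-2-ynoate
Product: 8 tert-butyl (2E)-9-[(tert-butyldimethylsilyl)oxy]-2-iodo-3,7,7-trimethylnon-2-enoate, via alkenylcuprate 7 (not isolated)
Conditions: CuI, MeLi (2.0 equiv), THF, 0 °C; then 6, −78 °C; then I2, −78 °C
Reagents that add atoms: lithium dimethylcuprate, [Li+].C[Cu-]C; iodine, [I][I]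
Why: syn-carbocupration of the ynoate at −78 °C followed by iodinolysis with retention fixes the C9=C10 geometry (new C10 methyl cis to iodine, chain cis to the ester); the bulky tert-butyl ester suppresses 1,2-addition.

Step 6
Reactants: 9 3,3-diethoxyprop-1-yne
Product: 10 tributyl(3,3-diethoxyprop-1-en-2-yl)stannane
Conditions: Bu3SnH, Mo(CO)3(CNtBu)3 (cat.), hydroquinone, THF, 55 °C
Reagents that add atoms: tributyltin hydride, CCCC[SnH](CCCC)CCCC
Why: molybdenum-catalysed hydrostannation of a terminal alkyne with a propargylic oxygen substituent places tin on the internal carbon, giving the 2-metallated acrolein acetal (C7, C8, C12).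

Step 7
Reactants: 8 tert-butyl (2E)-9-[(tert-butyldimethylsilyl)oxy]-2-iodo-3,7,7-trimethylnon-2-enoate; 10 tributyl(3,3-diethoxyprop-1-en-2-yl)stannane
Product: 11 tert-butyl (2Z)-9-[(tert-butyldimethylsilyl)oxy]-2-(3,3-diethoxyprop-1-en-2-yl)-3,7,7-trimethylnon-2-enoate
Conditions: Pd2(dba)3 (cat.), AsPh3, CuI (cat.), NMP, 45 °C
Reagents that add atoms: none
Why: Stille coupling with retention at both alkenyl carbons forms the C8–C9 bond of the cross-conjugated diene; the copper co-catalyst and the weakly binding arsine are the usual remedy for hindered partners.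

Step 8
Reactants: 11 tert-butyl (2Z)-9-[(tert-butyldimethylsilyl)oxy]-2-(3,3-diethoxyprop-1-en-2-yl)-3,7,7-trimethylnon-2-enoate
Product: 12 tert-butyl (2Z)-2-(3,3-diethoxyprop-1-en-2-yl)-9-hydroxy-3,7,7-trimethylnon-2-enoate
Conditions: TBAF, THF, 0 °C
Reagents that add atoms: none
Why: fluoride desilylation of a primary silyl ether; the acetal, tert-butyl ester and diene are inert.

Step 9
Reactants: 12 tert-butyl (2Z)-2-(3,3-diethoxyprop-1-en-2-yl)-9-hydroxy-3,7,7-trimethylnon-2-enoate
Product: 13 tert-butyl (2Z)-2-(3,3-diethoxyprop-1-en-2-yl)-3,7,7-trimethyl-9-oxonon-2-enoate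
Conditions: Dess–Martin periodinane, NaHCO3, CH2Cl2, 0 → 23 °C
Reagents that add atoms: none
Why: Dess–Martin oxidation under buffered, non-aqueous conditions gives the β-quaternary aldehyde (C6) without touching the acetal or the diene.

Step 10
Reactants: 13 tert-butyl (2Z)-2-(3,3-diethoxyprop-1-en-2-yl)-3,7,7-trimethyl-9-oxonon-2-enoate
Product: 16 tert-butyl (4aS,8aS)-2-(diethoxymethyl)-5,5,8a-trimethyl-4a,5,6,7,8,8a-hexahydronaphthalene-1-carboxylate, via enamine 14 (not isolated), via aminooctalin 15 (not isolated)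
Conditions: (R)-2-[diphenyl(trimethylsilyloxy)methyl]pyrrolidine (20 mol %), PhCO2H (20 mol %), 4 Å MS, toluene, 23 → 50 °C
Reagents that add atoms: none
Why: Proposed new method: the amine condenses with aldehyde 13 to the (E)-enamine 14, whose nucleophilic carbon C5 adds to C10, the β-carbon of the α-vinyl acrylate (6-exo-trig closure of ring A), and the resulting ester dienolate closes ring B through C7 onto the iminium carbon C6 (6-(enolendo)-exo-trig, overall an inverse-electron-demand [4+2]) to give amine 15, which loses the protonated catalyst by E1cB elimination through the vinylogously acidic C7–H and so releases diene 16 and turns the catalyst over. The closest known reaction types are the thermal cycloaddition of aldehyde enamines to 2,4-dienoates and 2-(alkoxycarbonyl)dienes followed by amine elimination to cyclohexa-1,3-dienes, and aminocatalytic inverse-electron-demand Diels–Alder reactions of aldehydes; new is the intramolecular, catalytic version that builds a quaternary ring-fusion carbon. C5 is set by the catalyst: in the (E)-enamine the diphenyl(silyloxy)methyl group of the (R)-amine shields the Si face of C5, so C10 bonds to its Re face (4aS). C10 is set by the chair-like six-atom tether, in which the enamine and acrylate planes are pseudo-equatorial and only the C10 methyl is axial, so H5 and the C10 methyl should end up trans (8aS); the competing chairs put the fully substituted C9 or the enamine carbon C6 axial. The step needs regioselectivity (C5 to C10, not to C7), which the tether length and the polarisation of the diene by the C11 ester secure, and elimination towards C7 rather than C5, which only the C7–H acidity allows; the transient C6 stereocentre is erased.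

Step 11
Reactants: 16 tert-butyl (4aS,8aS)-2-(diethoxymethyl)-5,5,8a-trimethyl-4a,5,6,7,8,8a-hexahydronaphthalene-1-carboxylate
Product: 18 tert-butyl (1S,4aS,8aS)-2-(diethoxymethyl)-1-hydroxy-5,5,8a-trimethyl-4-oxo-1,4,4a,5,6,7,8,8a-octahydronaphthalene-1-carboxylate, via endoperoxide 17 (not isolated)
Conditions: O2, tetraphenylporphyrin (cat.), visible light, CH2Cl2, −78 °C; then Et3N, 0 °C
Reagents that add atoms: dioxygen, O=O
Why: singlet oxygen should add [4+2] across the s-cis diene C6=C7–C8=C9 from the α face, opposite the axial C10 methyl and the 4β methyl, which puts the new C9–O bond α and the ester β (1S), and the Kornblum–DeLaMare rearrangement can only remove the single C6–H, giving the C6 ketone and the free 9α-hydroxyl with C7=C8 in place.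

Step 12
Reactants: 18 tert-butyl (1S,4aS,8aS)-2-(diethoxymethyl)-1-hydroxy-5,5,8a-trimethyl-4-oxo-1,4,4a,5,6,7,8,8a-octahydronaphthalene-1-carboxylate
Product: 19 tert-butyl (1S,4R,4aS,8aS)-2-(diethoxymethyl)-1,4-dihydroxy-5,5,8a-trimethyl-1,4,4a,5,6,7,8,8a-octahydronaphthalene-1-carboxylate
Conditions: NaBH4, CeCl3·7H2O, EtOH, −78 → −40 °C
Reagents that add atoms: none
Why: Luche 1,2-reduction, in which hydride should reach C6 from the α face because the β face is blocked by the syn-axial C10 and 4β methyls, giving the axial 6β-alcohol (4R); ethanol as solvent avoids acetal exchange.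

Step 13
Reactants: 20 (2E,4E)-hexa-2,4-dienal; 21 malonic acid
Product: 22 (2E,4E,6E)-octa-2,4,6-trienoic acid
Conditions: pyridine, piperidine (cat.), 90 °C
Reagents that add atoms: none
Why: Doebner–Knoevenagel condensation with decarboxylation gives the (E)-configured new double bond under thermodynamic control.

Step 14
Reactants: 19 tert-butyl (1S,4R,4aS,8aS)-2-(diethoxymethyl)-1,4-dihydroxy-5,5,8a-trimethyl-1,4,4a,5,6,7,8,8a-octahydronaphthalene-1-carboxylate; 22 (2E,4E,6E)-octa-2,4,6-trienoic acid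
Product: 24 tert-butyl (1S,4R,4aS,8aS)-2-(diethoxymethyl)-1-hydroxy-5,5,8a-trimethyl-4-{[(2E,4E,6E)-octa-2,4,6-trienoyl]oxy}-1,4,4a,5,6,7,8,8a-octahydronaphthalene-1-carboxylate, via mixed anhydride 23 (not isolated)
Conditions: 22, 2,4,6-Cl3C6H2COCl, Et3N, THF, 23 °C; then 19, DMAP, toluene, 40 °C
Reagents that add atoms: none
Why: Yamaguchi esterification, in which the mixed anhydride acylates the secondary allylic 6β-hydroxyl under DMAP catalysis while the tertiary 9α-hydroxyl between two fully substituted carbons should not react; no stereocentre is touched.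

Step 15
Reactants: 24 tert-butyl (1S,4R,4aS,8aS)-2-(diethoxymethyl)-1-hydroxy-5,5,8a-trimethyl-4-{[(2E,4E,6E)-octa-2,4,6-trienoyl]oxy}-1,4,4a,5,6,7,8,8a-octahydronaphthalene-1-carboxylate
Product: 25 ustusoic acid B
Conditions: TFA/CH2Cl2/H2O (10:10:1), 0 → 23 °C
Reagents that add atoms: water, O
Why: acidolysis cleaves the tert-butyl ester by alkyl–oxygen fission (no attack at the hindered acyl carbon) and hydrolyses the acetal to the conjugated aldehyde, while the trienoate should survive because ionisation at C6 or C9 would place a cation next to the electron-poor enal or the carboxyl.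

**Compound list**
1 | 3,3-dimethylpentane-1,5-diol | OCCC(C)(C)CCO | starting material
2 | 5-[(tert-butyldimethylsilyl)oxy]-3,3-dimethylpentan-1-ol | OCCC(C)(C)CCO[Si](C)(C)C(C)(C)C | intermediate
3 | tert-butyl[(5-iodo-3,3-dimethylpentyl)oxy]dimethylsilane | ICCC(C)(C)CCO[Si](C)(C)C(C)(C)C | intermediate
4 | tert-butyl{[3,3-dimethyl-8-(trimethylsilyl)oct-7-yn-1-yl]oxy}dimethylsilane | C[Si](C)(C)C#CCCCC(C)(C)CCO[Si](C)(C)C(C)(C)C | intermediate
5 | {8-[(tert-butyldimethylsilyl)oxy]-6,6-dimethyloct-1-yn-1-yl}lithium | [Li]C#CCCCC(C)(C)CCO[Si](C)(C)C(C)(C)C | intermediate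
6 | tert-butyl 9-[(tert-butyldimethylsilyl)oxy]-7,7-dimethylnon-2-ynoate | CC(C)(C)OC(=O)C#CCCCC(C)(C)CCO[Si](C)(C)C(C)(C)C | intermediate
7 | lithium [(1E)-1-(tert-butoxycarbonyl)-8-[(tert-butyldimethylsilyl)oxy]-2,6,6-trimethyloct-1-en-1-yl](methyl)cuprate (copper cis to the new methyl) | [Li+].C[Cu-]/C(C(=O)OC(C)(C)C)=C(\C)CCCC(C)(C)CCO[Si](C)(C)C(C)(C)C | intermediate
8 | tert-butyl (2E)-9-[(tert-butyldimethylsilyl)oxy]-2-iodo-3,7,7-trimethylnon-2-enoate | CC(C)(C)OC(=O)/C(I)=C(/C)CCCC(C)(C)CCO[Si](C)(C)C(C)(C)C | intermediate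
9 | 3,3-diethoxyprop-1-yne | C#CC(OCC)OCC | starting material
10 | tributyl(3,3-diethoxyprop-1-en-2-yl)stannane | C=C(C(OCC)OCC)[Sn](CCCC)(CCCC)CCCC | intermediate
11 | tert-butyl (2Z)-9-[(tert-butyldimethylsilyl)oxy]-2-(3,3-diethoxyprop-1-en-2-yl)-3,7,7-trimethylnon-2-enoate | CC(C)(C)OC(=O)/C(C(=C)C(OCC)OCC)=C(/C)CCCC(C)(C)CCO[Si](C)(C)C(C)(C)C | intermediate
12 | tert-butyl (2Z)-2-(3,3-diethoxyprop-1-en-2-yl)-9-hydroxy-3,7,7-trimethylnon-2-enoate | CC(C)(C)OC(=O)/C(C(=C)C(OCC)OCC)=C(/C)CCCC(C)(C)CCO | intermediate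
13 | tert-butyl (2Z)-2-(3,3-diethoxyprop-1-en-2-yl)-3,7,7-trimethyl-9-oxonon-2-enoate | CC(C)(C)OC(=O)/C(C(=C)C(OCC)OCC)=C(/C)CCCC(C)(C)CC=O | intermediate
14 | tert-butyl (2Z,8E)-2-(3,3-diethoxyprop-1-en-2-yl)-9-{(2R)-2-[diphenyl(trimethylsilyloxy)methyl]pyrrolidin-1-yl}-3,7,7-trimethylnona-2,8-dienoate | CC(C)(C)OC(=O)/C(C(=C)C(OCC)OCC)=C(/C)CCCC(C)(C)/C=C/N1CCC[C@@H]1C(c1ccccc1)(c1ccccc1)O[Si](C)(C)C | intermediate
15 | tert-butyl (4S,4aS,8aS)-2-(diethoxymethyl)-4-{(2R)-2-[diphenyl(trimethylsilyloxy)methyl]pyrrolidin-1-yl}-5,5,8a-trimethyl-3,4,4a,5,6,7,8,8a-octahydronaphthalene-1-carboxylate | C[Si](C)(C)OC(c1ccccc1)(c1ccccc1)[C@H]1CCCN1[C@H]1CC(C(OCC)OCC)=C(C(=O)OC(C)(C)C)[C@@]2(C)CCCC(C)(C)[C@H]12 | intermediate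
16 | tert-butyl (4aS,8aS)-2-(diethoxymethyl)-5,5,8a-trimethyl-4a,5,6,7,8,8a-hexahydronaphthalene-1-carboxylate | C1=CC(C(OCC)OCC)=C(C(=O)OC(C)(C)C)[C@@]2(C)CCCC(C)(C)[C@H]12 | intermediate
17 | tert-butyl (1S,4S,4aS,8aS)-2-(diethoxymethyl)-5,5,8a-trimethyl-4a,5,6,7,8,8a-hexahydro-4H-1,4-epidioxynaphthalene-1-carboxylate (6α,9α-epidioxide) | CC(C)(C)OC(=O)[C@@]12OO[C@@H](C=C1C(OCC)OCC)[C@H]1C(C)(C)CCC[C@]21C | intermediate
18 | tert-butyl (1S,4aS,8aS)-2-(diethoxymethyl)-1-hydroxy-5,5,8a-trimethyl-4-oxo-1,4,4a,5,6,7,8,8a-octahydronaphthalene-1-carboxylate | O=C1C=C(C(OCC)OCC)[C@](O)(C(=O)OC(C)(C)C)[C@@]2(C)CCCC(C)(C)[C@H]12 | intermediate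
19 | tert-butyl (1S,4R,4aS,8aS)-2-(diethoxymethyl)-1,4-dihydroxy-5,5,8a-trimethyl-1,4,4a,5,6,7,8,8a-octahydronaphthalene-1-carboxylate | O[C@@H]1C=C(C(OCC)OCC)[C@](O)(C(=O)OC(C)(C)C)[C@@]2(C)CCCC(C)(C)[C@H]12 | intermediate
20 | (2E,4E)-hexa-2,4-dienal | C/C=C/C=C/C=O | starting material
21 | malonic acid | OC(=O)CC(=O)O | starting material
22 | (2E,4E,6E)-octa-2,4,6-trienoic acid | C/C=C/C=C/C=C/C(=O)O | intermediate
23 | (2E,4E,6E)-octa-2,4,6-trienoic 2,4,6-trichlorobenzoic anhydride | C/C=C/C=C/C=C/C(=O)OC(=O)c1c(Cl)cc(Cl)cc1Cl | intermediate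
24 | tert-butyl (1S,4R,4aS,8aS)-2-(diethoxymethyl)-1-hydroxy-5,5,8a-trimethyl-4-{[(2E,4E,6E)-octa-2,4,6-trienoyl]oxy}-1,4,4a,5,6,7,8,8a-octahydronaphthalene-1-carboxylate | C/C=C/C=C/C=C/C(=O)O[C@@H]1C=C(C(OCC)OCC)[C@](O)(C(=O)OC(C)(C)C)[C@@]2(C)CCCC(C)(C)[C@H]12 | intermediate
25 | ustusoic acid B | C/C=C/C=C/C=C/C(=O)O[C@@H]1C=C(C=O)[C@](O)(C(=O)O)[C@@]2(C)CCCC(C)(C)[C@H]12 | target

**Step count and risks**
Total step count: 15. Longest linear sequence: 13 (steps 1–5, 7–12, 14, 15).

Steps most likely to fail: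

1. Step 10 (proposed new method). The hindered C5–C10 bond may form too slowly at temperatures the silyl ether catalyst tolerates. The amine may not be eliminated, so the catalyst does not turn over. Ring-fusion control may be lost, giving the cis-fused isomer. Fallback with known chemistry, setting out from 13: condensation with one full equivalent of (R)-2-(methoxymethyl)pyrrolidine (4 Å MS, toluene, 23 °C) should give the isolated auxiliary enamine tert-butyl (2Z,8E)-2-(3,3-diethoxyprop-1-en-2-yl)-9-[(2R)-2-(methoxymethyl)pyrrolidin-1-yl]-3,7,7-trimethylnona-2,8-dienoate F1. Heating F1 in toluene (80–110 °C) should effect the classical thermal cycloaddition of an aldehyde enamine to an ester-activated diene and give the amino-octalin tert-butyl (4S,4aS,8aS)-2-(diethoxymethyl)-4-[(2R)-2-(methoxymethyl)pyrrolidin-1-yl]-5,5,8a-trimethyl-3,4,4a,5,6,7,8,8a-octahydronaphthalene-1-carboxylate F2. Heating F2 with AcOH in toluene eliminates the auxiliary amine, and the route is rejoined at 16.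

2. Step 11. Singlet oxygen may react sluggishly with the ester-deactivated, hindered diene, or the ene reaction at the allylic C5–H may compete. Fallback, setting out from 16: epoxidation of the distal C6=C7 bond from the α face (mCPBA, NaHCO3, CH2Cl2, 0 °C) should give the vinyl epoxide tert-butyl 12,12-diethoxy-6α,7α-epoxydrim-8-en-11-oate F3. Reductive opening with SmI2 (THF/MeOH, −78 °C) should give tert-butyl 12,12-diethoxy-6α-hydroxydrim-7-en-11-oate F4. Double deprotonation with LiN(iPr)2 (2.2 equiv, THF, −78 °C) and oxidation of the alkoxide–ester enolate with 2-(phenylsulfonyl)-3-phenyloxaziridine from the α face should give tert-butyl 12,12-diethoxy-6α,9α-dihydroxydrim-7-en-11-oate F5. MnO2 (CH2Cl2) oxidises the allylic secondary alcohol, and the route is rejoined at 18.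

3. Step 14. Acylation of the axial 6β-hydroxyl, shielded by two syn-axial methyls, may be incomplete, with isomerisation or oligomerisation of the activated trienoyl donor on prolonged heating. Fallback, setting out from 19: esterification with the small diethylphosphonoacetic acid (DCC, DMAP, CH2Cl2) should give the phosphonoacetate tert-butyl (1S,4R,4aS,8aS)-4-{[2-(diethoxyphosphoryl)acetyl]oxy}-2-(diethoxymethyl)-1-hydroxy-5,5,8a-trimethyl-1,4,4a,5,6,7,8,8a-octahydronaphthalene-1-carboxylate F6. Horner–Wadsworth–Emmons olefination of F6 with (2E,4E)-hexa-2,4-dienal 20 (LiCl, DBU, MeCN) builds the (2E) double bond on the ester, and the route is rejoined at 24.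

Further compounds
F1 | step 10 | tert-butyl (2Z,8E)-2-(3,3-diethoxyprop-1-en-2-yl)-9-[(2R)-2-(methoxymethyl)pyrrolidin-1-yl]-3,7,7-trimethylnona-2,8-dienoate | COC[C@H]1CCCN1/C=C/C(C)(C)CCC/C(C)=C(\C(=O)OC(C)(C)C)C(=C)C(OCC)OCC
F2 | step 10 | tert-butyl (4S,4aS,8aS)-2-(diethoxymethyl)-4-[(2R)-2-(methoxymethyl)pyrrolidin-1-yl]-5,5,8a-trimethyl-3,4,4a,5,6,7,8,8a-octahydronaphthalene-1-carboxylate | COC[C@H]1CCCN1[C@H]1CC(C(OCC)OCC)=C(C(=O)OC(C)(C)C)[C@@]2(C)CCCC(C)(C)[C@H]12
F3 | step 11 | tert-butyl 12,12-diethoxy-6α,7α-epoxydrim-8-en-11-oate | CC(C)(C)OC(=O)C1=C(C(OCC)OCC)[C@@H]2O[C@@H]2[C@H]2C(C)(C)CCC[C@]12C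
F4 | step 11 | tert-butyl 12,12-diethoxy-6α-hydroxydrim-7-en-11-oate | O[C@H]1C=C(C(OCC)OCC)[C@H](C(=O)OC(C)(C)C)[C@@]2(C)CCCC(C)(C)[C@H]12
F5 | step 11 | tert-butyl 12,12-diethoxy-6α,9α-dihydroxydrim-7-en-11-oate | O[C@H]1C=C(C(OCC)OCC)[C@](O)(C(=O)OC(C)(C)C)[C@@]2(C)CCCC(C)(C)[C@H]12
F6 | step 14 | tert-butyl (1S,4R,4aS,8aS)-4-{[2-(diethoxyphosphoryl)acetyl]oxy}-2-(diethoxymethyl)-1-hydroxy-5,5,8a-trimethyl-1,4,4a,5,6,7,8,8a-octahydronaphthalene-1-carboxylate | CCOP(=O)(OCC)CC(=O)O[C@@H]1C=C(C(OCC)OCC)[C@](O)(C(=O)OC(C)(C)C)[C@@]2(C)CCCC(C)(C)[C@H]12
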